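## Structural features

The target 7 is an achiral, hexabrominated diaryl ether. Ring A carries a methoxy group on C1, the bridging ether oxygen on C2 and a bromine on each of C3 to C6. Ring B is a phenol with the ether oxygen on C1', the free hydroxyl on the neighbouring C6', bromine on C3' and C5', and hydrogen only on C2' and C4'. The rings are joined by the single C2–O–C1' bridge, which is flanked by a bromine and the methoxy group on ring A and lies ortho to the hydroxyl on ring B. There is no stereocentre in 7, so the only stereochemical event in the plan is the transient creation of two adjacent ring-fusion centres that are erased on aromatization. The fragile parts are the six aryl C–Br bonds (reducing, organometallic or zerovalent-metal conditions), the free ring B phenol (oxidation) and the methyl ether (strong acid when hot). The real difficulty is the diaryl ether bond: the ring A oxygen belongs to an electron-poor, doubly ortho-substituted phenol that is a poor partner in substitution or copper-mediated coupling, and the two ring A oxygens must also be told apart. The key step exploits two facts: the C1/C2 dioxygen pattern flanked by four bromines is the oxidation pattern of tetrabromo-o-benzoquinone, and the adjacent oxygenated carbons C1' and C6' of ring B map onto the C=C bond of a cyclohexanone enol ether. The C3' and C5' bromines are para and ortho to the C6' hydroxyl, which is where electrophilic bromination of the ring B phenol goes unaided.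

## Logic of the disconnections

**7 ⇒ 5 (through 6).** The C3'–Br and C5'–Br bonds are cut and ring B is taken back from the phenol to the cyclohexanone oxidation level, with C6' as the carbonyl carbon. The cut is made there because both bromines sit ortho and para to the hydroxyl of 6, and because 6 is the dehydrogenated form of an α-aryloxy cyclohexanone; bromine can serve both purposes. The gain is that ring B becomes a plain six-membered ketone and the hindered diaryl ether becomes an alkyl aryl ether next to a carbonyl group. The forward step must remove six hydrogens and add two bromines without breaking the C1'–O bond while ring B is still saturated, without cleaving the methyl ether, and without a third bromination at C4'.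

**5 ⇒ 3 (through 4).** The O–CH3 bond on the C1 oxygen of ring A is cut, and that oxygen is tied back to C6' as part of a silyl ketal. In 3 the two ring A oxygens are already different: one is a stable ether to C1', the other is a ketal oxygen on C6'. Unmasking the ketal therefore frees exactly one phenoxide, 4. The gain is that no monoprotection of a symmetric catechol is needed. The forward step must collapse the ketal towards the phenoxide and methylate on oxygen under conditions that leave the enolizable α-aryloxy ketone alone.

**3 ⇒ 1 + 2.** The two bonds O–C10a (the later O–C1' bond) and O–C4a (the transient O–C6' bond) are cut, opening the 1,4-dioxine ring. Quinone 1 supplies ring A with both oxygens and all four bromines, and enol ether 2 supplies the six carbons of ring B with its oxygen at the ketone level. The gain is maximal: both partners are commercial, and the hindered C–O bond is made by a cycloaddition in which the ortho bromines help by blocking the ring carbons and raising electrophilicity. The forward step must make O,O-cycloaddition win over redox reactions between the quinone and the enol ether and over bond formation at carbon.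

## Other disconnections considered

**Alternative 1:** The cut is at C1'–C2' and C5'–C6' of ring B. C2' to C5' with both bromines would come from 3,5-dibromo-2H-pyran-2-one A2. C1' and C6' with their oxygens would come from the bis(trimethylsilyl) ketene acetal A3 of the ring A aryloxyacetic acid.
- Forward key step: [4+2] cycloaddition of A3 onto A2, with the nucleophilic CH(OAr) carbon bonding to C6 of the pyrone. Cycloreversion with loss of CO2 and elimination of Me3SiOH would give the aryl silyl ether A1, one desilylation from 7.
- In its favour: the C3' and C5' bromines arrive in their final places, and there is no late oxidation and no electrophilic bromination. Over-bromination at C4' and acid-promoted loss of ring A cannot occur. On control of the ring B halogen pattern and on mildness of the endgame this alternative is the better one. Its regiochemistry rests on the polarization of the dibromopyrone, which makes it the equal of the chosen plan with its symmetric quinone.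
- Against it: A3 needs the ring A phenol F2 (introduced with the fallback to step 1), its O-alkylation with a haloacetate, ester cleavage and double silylation, and A2 needs its own preparation. The electron-poor aryloxy group makes A3 a weaker donor and the two silyloxy groups make it hydrolytically delicate. Conjugate addition with opening of the pyrone ring can compete with cycloaddition, and the bridged lactone normally needs heating to lose CO2.
- Comparison: mechanistically the two cycloadditions are of comparable standing. In step economy the chosen plan is clearly shorter, three steps from two commercial compounds against about six in the longest line plus the pyrone.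

**Alternative 2:** The cut is at C4'–C5' and C5'–C6', so C5' with its bromine is excised as a one-carbon unit and ring B contracts to a cyclopentadiene.
- Forward key step: dibromocarbene would add to the silyl enol ether double bond of 2-(trimethylsilyloxy)-3-(2,3,4,5-tetrabromo-6-methoxyphenoxy)cyclopenta-1,3-diene A5. The dibromocyclopropane would open with loss of bromide and the silyl group, and the bromodienone would tautomerize to the 2-bromophenol A4. One bromination para to the hydroxyl (C3') would finish the synthesis.
- In its favour: C5'–Br is installed by construction, and the last bromination has only one ortho/para site left. On regiochemical certainty of the bromine pattern it is the equal of, or slightly better than, the chosen plan. Ring expansion of halocyclopropanated enol ethers is an established reaction type.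
- Against it: A5 is a cross-conjugated silyloxycyclopentadiene that can isomerize by 1,5-hydrogen shifts, dimerize by Diels–Alder reaction and hydrolyse. It has two enol ether double bonds, and the carbene must choose the silylated one. Its precursor, a 2-aryloxycyclopentenone derived from the hindered ring A phenol F2, is several steps away. Carbene generation from bromoform and KOtBu is harsh for a base-sensitive polybromide.
- Comparison: structurally, the ether bond must be made by substitution with a poor phenol nucleophile instead of by cycloaddition. Mechanistically, three selectivity demands are stacked (site of carbene attack, integrity of the diene, mode of ring opening) where the chosen plan has one. In step count it is at least twice as long.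

**Alternative 3:** The cut is at C1'–C2' and C4'–C5', dividing ring B into a three-carbon ketone unit (C1', C6', C5') and a three-carbon dialdehyde unit (C2', C3', C4').
- Forward key step: a double aldol-type condensation of 1-(2,3,4,5-tetrabromo-6-methoxyphenoxy)propan-2-one A7 with bromomalonaldehyde A8, in the manner of the classical nitromalonaldehyde–ketone phenol synthesis. Dehydration and tautomerization would give the 4-bromophenol A6, and bromination at the only free ortho position (C5') would complete 7.
- In its favour: the reagents are cheap, C3'–Br is placed without ambiguity, the final bromination has a single activated site, and no oxidation of a saturated ring is needed. In regiochemical security it is the equal of the chosen plan. In length (about four steps from the ring A phenol F2 stage) it is within one step of the chosen plan.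
- Against it: A8 is largely enolized or ionized in base and is therefore a much weaker electrophile than the nitro analogue on which the analogy rests, and it can also act as an alkylating agent at its C–Br bond. The ring closure must engage the weakly acidic methyl group of A7 as well as its activated methylene. Aqueous base may expel the aryloxide from A7.
- Comparison: its ring-forming step is the least secure of the four considered, whereas the chosen cycloaddition belongs to an established class.

Key step: step 1

Assumption (remark on the chemistry): 3, 4 and 5 are racemates. Because 7 is achiral, neither the relative nor the absolute configuration of these intermediates affects the outcome. Crude 3 is assumed to be carried into step 2 without chromatography, since a mixed silyl ketal of this kind is sensitive to silica gel.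

## Steps

**Step 1**
Reactants: 1 tetrabromo-1,2-benzoquinone (o-bromanil); 2 1-(trimethylsilyloxy)cyclohexene
Product: 3 cis-6,7,8,9-tetrabromo-4a-(trimethylsilyloxy)-1,2,3,4,4a,10a-hexahydrodibenzo[b,e][1,4]dioxine (racemic, 4aR*,10aR*)
Conditions: 2 (1.2 equiv), toluene, −30 °C → rt, N2, dark; evaporate and use crude
Reagents that add atoms: none
Why: This is an inverse-electron-demand hetero-Diels–Alder reaction in which the O=C–C=O unit of 1, made strongly electron-poor by two carbonyl groups and four bromines, is the four-atom heterodiene and the electron-rich enol ether C=C of 2 is the two-atom partner; the closest known reaction type is the cycloaddition of tetrahalo-o-quinones with enol ethers, enamines and styrenes to give 2,3-dihydro-1,4-benzodioxines. Bond formation should be asynchronous, the O–C10a bond to the nucleophilic β-carbon of the enol ether leading and the O–C4a bond following, in the limit through a silyloxocarbenium/aryloxide zwitterion. The 1,4-dioxine ring is closed by the intermolecular [4+2] annulation itself, and in the stepwise limit the second bond forms by 6-exo-trig attack of the aryloxide on the oxocarbenium carbon. The two new centres C4a and C10a are set together by suprafacial addition across the ring-constrained cis double bond, which gives the cis ring fusion; no facial control is needed because the adduct is racemic and both centres disappear in step 3. The selectivity required is chemoselectivity for O,O-addition over dehydrogenation of 2 by hydride or electron transfer, over bond formation at the quinone ring carbons and over reaction of the quinone as a carbodiene. This is secured by the four bromines that block every ring carbon, by the aromatic stabilization gained when both oxygens become aryl ether oxygens, and by a nonpolar solvent and low temperature that disfavour free ions and radical ions. Regiochemistry is not an issue because 1 is symmetric. If silyl transfer to the phenolic oxygen opened the ketal, the isomer formed would be funnelled to the same phenoxide 4 in step 2.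

**Step 2**
Reactants: 3 cis-6,7,8,9-tetrabromo-4a-(trimethylsilyloxy)-1,2,3,4,4a,10a-hexahydrodibenzo[b,e][1,4]dioxine
Product: 5 2-(2,3,4,5-tetrabromo-6-methoxyphenoxy)cyclohexan-1-one (racemic), via cesium phenolate 4 (not isolated)
Conditions: CsF (1.5 equiv), MeI (1.5 equiv), DMF, 0 °C → rt
Reagents that add atoms: iodomethane, CI
Why: Fluoride cleaves the O–Si bond (desilylation), and the hemiketal alkoxide collapses to the ketone by expelling the far more stable tetrabromophenoxide 4, the only good nucleophile present, which is O-methylated by iodomethane in an SN2 reaction (Williamson ether synthesis). Only the oxygen that was bonded to C4a is released, so the methyl group goes to the correct ring A oxygen by construction; the single centre of 5 is the former C10a, stays racemic and is removed in step 3.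

**Step 3**
Reactants: 5 2-(2,3,4,5-tetrabromo-6-methoxyphenoxy)cyclohexan-1-one
Product: 7 2,4-dibromo-6-(2,3,4,5-tetrabromo-6-methoxyphenoxy)phenol (target), via ring B phenol 6 (not isolated)
Conditions: Br2 (2.1 equiv), anhydrous AcOH, 20 → 70 °C; then Br2 (2.1 equiv), 20 °C; aq. NaHSO3
Reagents that add atoms: bromine, BrBr
Why: Acid-catalysed enolization, α-bromination and loss of HBr, run twice, should dehydrogenate the cyclohexanone to phenol 6 (halogenative aromatization of a cyclohexanone), and 6 should then undergo electrophilic aromatic bromination at C5' and C3', the only positions ortho and para to its hydroxyl. Bromine taken up at the α'- or γ-carbon before aromatization ends on the same two ring positions, so the possible orders of events converge; ring A has no free position, and the diaryl ether is inert once ring B is aromatic.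

## Compound list

1 | tetrabromo-1,2-benzoquinone (3,4,5,6-tetrabromocyclohexa-3,5-diene-1,2-dione, o-bromanil) | O=C1C(=O)C(Br)=C(Br)C(Br)=C1Br | starting material
2 | 1-(trimethylsilyloxy)cyclohexene | C[Si](C)(C)OC1=CCCCC1 | starting material
3 | cis-6,7,8,9-tetrabromo-4a-(trimethylsilyloxy)-1,2,3,4,4a,10a-hexahydrodibenzo[b,e][1,4]dioxine, racemic (4aR*,10aR*; one enantiomer drawn) | C[Si](C)(C)O[C@]12CCCC[C@H]1Oc1c(Br)c(Br)c(Br)c(Br)c1O2 | intermediate
4 | cesium 2,3,4,5-tetrabromo-6-[(2-oxocyclohexyl)oxy]phenolate, racemic (one enantiomer drawn) | [Cs+].[O-]c1c(Br)c(Br)c(Br)c(Br)c1O[C@@H]1CCCCC1=O | intermediate (not isolated)
5 | 2-(2,3,4,5-tetrabromo-6-methoxyphenoxy)cyclohexan-1-one, racemic (one enantiomer drawn) | COc1c(Br)c(Br)c(Br)c(Br)c1O[C@@H]1CCCCC1=O | intermediate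
6 | 2-(2,3,4,5-tetrabromo-6-methoxyphenoxy)phenol | COc1c(Br)c(Br)c(Br)c(Br)c1Oc1ccccc1O | intermediate (not isolated)
7 | 2,4-dibromo-6-(2,3,4,5-tetrabromo-6-methoxyphenoxy)phenol | COc1c(Br)c(Br)c(Br)c(Br)c1Oc1cc(Br)cc(Br)c1O | target

## Step count and least certain steps

Total step count: 3. Longest linear sequence: 3 steps (1 + 2 → 3 → 5 → 7).

**Step 1 (key step).** The most likely failure is redox interception: electron or hydride transfer from the enol ether to the strongly oxidizing quinone, which dehydrogenates 2 and reduces 1 instead of joining them through oxygen. Hydrolysis of the silyl enol ether by adventitious acid or water is a second risk.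
Fallback: the C1'–O bond would be made by Williamson alkylation instead of cycloaddition. The fallback sets out from 2 and returns at 5, bypassing steps 1 and 2. Treatment of 2 with NBS in THF at 0 °C, followed by aqueous work-up, should give 2-bromocyclohexan-1-one F1. Separately, exhaustive bromination of commercial guaiacol (excess Br2, cat. FeBr3, AcOH, 60 °C) should give 3,4,5,6-tetrabromo-2-methoxyphenol F2. Heating F2 with K2CO3 and F1 in DMF at 50 °C should then give 5. The weak point of this fallback is the low nucleophilicity of the hindered phenoxide towards a secondary α-bromo ketone.

**Step 3.** The most likely failure is cleavage of the C1'–O bond while ring B is still saturated. This can happen by ionization or bromide displacement at the α-carbon, or by hydrolysis of an α-brominated intermediate by traces of water. Incomplete aromatization, a third bromination at C4' (para to the ether oxygen) and acid-promoted demethylation at the higher temperature are further risks.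
Fallback: oxidation and bromination would be separated, and the first dehydrogenation done under basic, bromine-free conditions. The fallback sets out from 5 and returns at 7.
- The kinetic α'-enolate of 5 (LiN(iPr)2, THF, −78 °C) would be treated with N-tert-butylbenzenesulfinimidoyl chloride at −78 °C to give 6-(2,3,4,5-tetrabromo-6-methoxyphenoxy)cyclohex-2-en-1-one F4 by sulfinimidoyl transfer and syn-elimination.
- F4 would be aromatized with catalytic I2 in DMSO at 80 °C, a known conversion of cyclohexenones into phenols, to give 6, this time isolated.
- 6 would be brominated with NBS (2.05 equiv) in MeCN at 0 °C to give 7.
A regioisomeric enone from the first operation would converge on 6 in the second.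

**Step 2.** The most likely failure is methylation at the wrong site, either at the hemiketal oxygen before the ketal collapses or at carbon of the enolate formed by the basic fluoride. Base-induced degradation of the α-aryloxy ketone is also possible.
Fallback: unmasking and methylation would be separated, and the methylation run without base. The fallback sets out from 3 and returns at 5. Hydrolysis of 3 with 1 M HCl in THF at rt should give 2-(2,3,4,5-tetrabromo-6-hydroxyphenoxy)cyclohexan-1-one F3. The acidic phenol of F3 would then be methylated by a Mitsunobu reaction (MeOH, PPh3, DIAD, THF, 0 °C → rt) to give 5.

## Further compounds

F1 | step 1 | 2-bromocyclohexan-1-one (racemic) | O=C1CCCCC1Br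
F2 | step 1 | 3,4,5,6-tetrabromo-2-methoxyphenol | COc1c(O)c(Br)c(Br)c(Br)c1Br
F3 | step 2 | 2-(2,3,4,5-tetrabromo-6-hydroxyphenoxy)cyclohexan-1-one (racemic; one enantiomer drawn) | Oc1c(Br)c(Br)c(Br)c(Br)c1O[C@@H]1CCCCC1=O
F4 | step 3 | 6-(2,3,4,5-tetrabromo-6-methoxyphenoxy)cyclohex-2-en-1-one (racemic; one enantiomer drawn) | COc1c(Br)c(Br)c(Br)c(Br)c1O[C@@H]1CCC=CC1=O
A1 | alternative 1 | [2,4-dibromo-6-(2,3,4,5-tetrabromo-6-methoxyphenoxy)phenoxy]trimethylsilane | COc1c(Br)c(Br)c(Br)c(Br)c1Oc1cc(Br)cc(Br)c1O[Si](C)(C)C
A2 | alternative 1 | 3,5-dibromo-2H-pyran-2-one | O=C1OC=C(Br)C=C1Br
A3 | alternative 1 | 1,2,3,4-tetrabromo-5-{[2,2-bis(trimethylsilyloxy)ethenyl]oxy}-6-methoxybenzene | COc1c(Br)c(Br)c(Br)c(Br)c1OC=C(O[Si](C)(C)C)O[Si](C)(C)C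
A4 | alternative 2 | 2-bromo-6-(2,3,4,5-tetrabromo-6-methoxyphenoxy)phenol | COc1c(Br)c(Br)c(Br)c(Br)c1Oc1cccc(Br)c1O
A5 | alternative 2 | 2-(trimethylsilyloxy)-3-(2,3,4,5-tetrabromo-6-methoxyphenoxy)cyclopenta-1,3-diene | COc1c(Br)c(Br)c(Br)c(Br)c1OC1=CCC=C1O[Si](C)(C)C
A6 | alternative 3 | 4-bromo-2-(2,3,4,5-tetrabromo-6-methoxyphenoxy)phenol | COc1c(Br)c(Br)c(Br)c(Br)c1Oc1cc(Br)ccc1O
A7 | alternative 3 | 1-(2,3,4,5-tetrabromo-6-methoxyphenoxy)propan-2-one | COc1c(Br)c(Br)c(Br)c(Br)c1OCC(C)=O
A8 | alternative 3 | 2-bromopropanedial (bromomalonaldehyde) | O=CC(Br)C=O
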